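## Retrosynthetic overview

1. Target 40 ← NAP removal ← C2 inversion (ketone, chelation-controlled reduction) ← one hydroxyl-directed double epoxidation (C3–C4 and C13–C14) of macrocyclic triene 35.
2. The ten-membered ring of 35 is closed last, by ring-closing metathesis at C3=C4 (Z) of seco-tetraene 34.
3. 34 ← C8–C9 union of cyclohexene aldehyde 14 and lactone allyl bromide 28 by zinc Barbier γ-allylation (sets C8 and C9), then methylene reduction (C17).
4. 14 ← catalytic asymmetric Diels–Alder (cyclohexene ring, C1/C10), vinylzinc addition (C2), enolate methylation and epimerisation (C11), CBS reduction (C12).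
5. 28 ← Sharpless epoxidation and chloride opening (C6, C7), Schobert tetronate synthesis (lactone ring), enyne metathesis (diene), hydroxymethylation and bromination. Ring order: cyclohexene → butenolide → ten-membered ring → two oxiranes.

Assumption: 3 and 15 are bought, the antipode of each chiral catalyst that gives the drawn configuration is the one used, and late compounds carry briarane locants (C1–C14 carbocycle, Me-15 on C1, C16 on C5, C17(Me-18)–C19(=O) lactone, Me-20 on C11).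

## Route

Step 1
Reactants: 1 (E)-4-(dimethylamino)but-3-en-2-one
Product: 2 (E)-3-(tert-butyldimethylsilyloxy)-N,N-dimethylbuta-1,3-dien-1-amine
Conditions: KHMDS, THF, −78 °C; TBSCl
Reagents that add atoms: tert-butyl(chloro)dimethylsilane, CC(C)(C)[Si](C)(C)Cl
Why: O-silylation of the potassium enolate of the vinylogous amide gives the 1-amino-3-siloxy diene (Rawal diene synthesis); no stereocentre is formed.

Step 2
Reactants: 2 (E)-3-(tert-butyldimethylsilyloxy)-N,N-dimethylbuta-1,3-dien-1-amine; 3 (E)-4,4-dimethoxy-2-methylbut-2-enal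
Product: 5 (1S,6S)-6-(dimethoxymethyl)-1-methyl-4-oxocyclohex-2-ene-1-carbaldehyde, via cycloadduct 4 (not isolated)
Conditions: Cr(III)–salen·SbF6 (Jacobsen type, 5 mol %), 4 Å MS, CH2Cl2, −40 °C; then AcCl, −78 → 0 °C
Reagents that add atoms: none
Why: Enantioselective Diels–Alder reaction in which the E geometry of 3 fixes CHO and acetal trans at the new quaternary/tertiary pair, the catalyst sets the absolute sense, and N-acylation/β-elimination unmasks the enone.

Step 3
Reactants: 5 (1S,6S)-6-(dimethoxymethyl)-1-methyl-4-oxocyclohex-2-ene-1-carbaldehyde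
Product: 6 (4S,5S)-5-(dimethoxymethyl)-4-[(1S)-1-hydroxyprop-2-enyl]-4-methylcyclohex-2-en-1-one
Conditions: (CH2=CH)2Zn, (−)-MIB (10 mol %), toluene, 0 °C; H2O
Reagents that add atoms: divinylzinc, C=C[Zn]C=C
Why: Amino-alcohol-catalysed vinylzinc addition is selective for the aldehyde over the enone and the ligand–zinc complex delivers vinyl to the Si face, setting the (S)-carbinol under ligand control.

Step 4
Reactants: 6 (4S,5S)-5-(dimethoxymethyl)-4-[(1S)-1-hydroxyprop-2-enyl]-4-methylcyclohex-2-en-1-one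
Product: 7 (4S,5S)-5-(dimethoxymethyl)-4-methyl-4-[(1S)-1-(triethylsilyloxy)prop-2-enyl]cyclohex-2-en-1-one
Conditions: TESCl, imidazole, DMF, 0 °C
Reagents that add atoms: chlorotriethylsilane, CC[Si](Cl)(CC)CC
Why: Silyl ether formation masks the carbinol for the enolate chemistry and keeps it from forming a lactol with the later aldehyde.

Step 5
Reactants: 7 (4S,5S)-5-(dimethoxymethyl)-4-methyl-4-[(1S)-1-(triethylsilyloxy)prop-2-enyl]cyclohex-2-en-1-one
Product: 9 (4S,5S,6S)-5-(dimethoxymethyl)-4,6-dimethyl-4-[(1S)-1-(triethylsilyloxy)prop-2-enyl]cyclohex-2-en-1-one, via lithium dienolate 8 (not isolated)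
Conditions: LDA, THF, −78 °C; MeI
Reagents that add atoms: iodomethane, CI
Why: Kinetic α′-deprotonation gives the cross-conjugated dienolate, which is alkylated anti to the neighbouring acetal-bearing carbon (enolate alkylation), giving the 5,6-trans isomer.

Step 6
Reactants: 9 (4S,5S,6S)-5-(dimethoxymethyl)-4,6-dimethyl-4-[(1S)-1-(triethylsilyloxy)prop-2-enyl]cyclohex-2-en-1-one
Product: 11 (4S,5S,6R)-5-(dimethoxymethyl)-4,6-dimethyl-4-[(1S)-1-(triethylsilyloxy)prop-2-enyl]cyclohex-2-en-1-one, via lithium dienolate 10 (not isolated)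
Conditions: LDA, THF, −78 °C; then t-BuCO2H, −78 °C
Reagents that add atoms: none
Why: Re-enolisation and kinetic protonation from the face opposite the adjacent acetal substituent (contra-thermodynamic epimerisation) places the methyl cis to the acetal, the C10/C11 relationship of the target.

Step 7
Reactants: 11 (4S,5S,6R)-5-(dimethoxymethyl)-4,6-dimethyl-4-[(1S)-1-(triethylsilyloxy)prop-2-enyl]cyclohex-2-en-1-one
Product: 12 (1S,4S,5S,6R)-5-(dimethoxymethyl)-4,6-dimethyl-4-[(1S)-1-(triethylsilyloxy)prop-2-enyl]cyclohex-2-en-1-ol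
Conditions: Me-CBS (0.3 equiv, matched enantiomer), catecholborane, toluene, −78 °C
Reagents that add atoms: none
Why: Corey–Bakshi–Shibata 1,2-reduction of the enone, with hydride delivered anti to the adjacent C-methyl (matched with the catalyst), gives the allylic alcohol cis to that methyl.

Step 8
Reactants: 12 (1S,4S,5S,6R)-5-(dimethoxymethyl)-4,6-dimethyl-4-[(1S)-1-(triethylsilyloxy)prop-2-enyl]cyclohex-2-en-1-ol
Product: 13 2-naphthylmethyl (NAP) ether of 12 at the ring hydroxyl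
Conditions: NaH, 2-(bromomethyl)naphthalene, Bu4NI (cat.), THF–DMF, 0 °C → rt
Reagents that add atoms: 2-(bromomethyl)naphthalene, BrCc1ccc2ccccc2c1
Why: Williamson etherification installs an oxidatively removable group that survives all later steps; no stereocentre is touched.

Step 9
Reactants: 13 2-naphthylmethyl (NAP) ether of 12
Product: 14 (1S,2S,5S,6R)-2,6-dimethyl-5-(naphthalen-2-ylmethoxy)-2-[(1S)-1-(triethylsilyloxy)prop-2-enyl]cyclohex-3-ene-1-carbaldehyde
Conditions: (CO2H)2 (cat.), wet SiO2, CH2Cl2, rt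
Reagents that add atoms: water, O
Why: Mild acetal hydrolysis on wet silica frees the aldehyde without cleaving the TES ether or epimerising the α-carbon.

Step 10
Reactants: 15 (E)-pent-2-en-4-yn-1-ol
Product: 16 [(2R,3R)-3-ethynyloxiran-2-yl]methanol
Conditions: Ti(OiPr)4 (10 mol %), D-(−)-DIPT (12 mol %), t-BuOOH, 4 Å MS, CH2Cl2, −20 °C
Reagents that add atoms: tert-butyl hydroperoxide, CC(C)(C)OO
Why: Sharpless asymmetric epoxidation of the E-allylic alcohol with the D-tartrate gives the (2R,3R)-epoxide under reagent control.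

Step 11
Reactants: 16 [(2R,3R)-3-ethynyloxiran-2-yl]methanol
Product: 17 (2R,3S)-3-chloropent-4-yne-1,2-diol
Conditions: ClTi(OiPr)3, THF, 0 °C → rt; aq. tartaric acid
Reagents that add atoms: chlorotitanium triisopropoxide, CC(C)O[Ti](Cl)(OC(C)C)OC(C)C
Why: Titanium-chelate-directed C3-selective epoxide opening puts chloride on the propargylic carbon with inversion, giving the anti chlorohydrin (C6/C7 of the target).

Step 12
Reactants: 17 (2R,3S)-3-chloropent-4-yne-1,2-diol
Product: 18 (2R,3S)-3-chloro-2-hydroxypent-4-ynoic acid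
Conditions: TEMPO (cat.), NaOCl (cat.), NaClO2, MeCN–phosphate buffer pH 6.7, 35 °C
Reagents that add atoms: sodium chlorite, [Na+].[O-]Cl=O
Why: TEMPO/chlorite oxidation is selective for the primary alcohol and runs near neutral pH, so the β-chloro-α-hydroxy stereodiad is preserved.

Step 13
Reactants: 18 (2R,3S)-3-chloro-2-hydroxypent-4-ynoic acid
Product: 19 naphthalen-2-ylmethyl (2R,3S)-3-chloro-2-hydroxypent-4-ynoate
Conditions: 2-(bromomethyl)naphthalene, KHCO3, DMF, rt
Reagents that add atoms: 2-(bromomethyl)naphthalene, BrCc1ccc2ccccc2c1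
Why: Carboxylate O-alkylation with a weak base avoids epoxide formation from the chlorohydrin and introduces the group that becomes the C8 oxygen substituent.

Step 14
Reactants: 20 methyl (triphenylphosphoranylidene)acetate
Product: 21 (triphenylphosphoranylidene)ethenone (Ph3P=C=C=O)
Conditions: NaHMDS, toluene, 60 °C
Reagents that add atoms: none
Why: Bestmann preparation: deprotonation of the ester ylide and loss of methoxide gives the cumulated ylide.

Step 15
Reactants: 19 naphthalen-2-ylmethyl (2R,3S)-3-chloro-2-hydroxypent-4-ynoate; 21 (triphenylphosphoranylidene)ethenone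
Product: 23 (5R)-5-[(1S)-1-chloroprop-2-ynyl]-4-(naphthalen-2-ylmethoxy)furan-2(5H)-one, via ester ylide 22 (not isolated)
Conditions: PhCO2H (cat.), THF, 65 °C
Reagents that add atoms: none
Why: Schobert tetronate synthesis: the hydroxyl adds to the cumulated ylide and the resulting ester ylide closes by intramolecular Wittig olefination of the ester carbonyl, whose alkoxy group becomes the 4-alkoxy substituent; both stereocentres are untouched.

Step 16
Reactants: 23 (5R)-5-[(1S)-1-chloroprop-2-ynyl]-4-(naphthalen-2-ylmethoxy)furan-2(5H)-one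
Product: 24 (5R)-5-[(1S)-1-chloroprop-2-ynyl]-3-iodo-4-(naphthalen-2-ylmethoxy)furan-2(5H)-one
Conditions: NIS, TFA (cat.), MeCN, rt
Reagents that add atoms: N-iodosuccinimide, O=C1CCC(=O)N1I
Why: Electrophilic iodination at the nucleophilic α-carbon of the push–pull (β-alkoxy enoate) alkene.

Step 17
Reactants: 24 (5R)-5-[(1S)-1-chloroprop-2-ynyl]-3-iodo-4-(naphthalen-2-ylmethoxy)furan-2(5H)-one
Product: 25 (5R)-5-[(1S)-1-chloro-2-methylidenebut-3-enyl]-3-iodo-4-(naphthalen-2-ylmethoxy)furan-2(5H)-one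
Conditions: Grubbs II (5 mol %), ethylene (1 atm), CH2Cl2, 40 °C
Reagents that add atoms: ethene, C=C
Why: Ethylene–alkyne cross enyne metathesis converts the terminal alkyne into the 2-substituted buta-1,3-diene (C4, C5, C16) without touching the stereocentres.

Step 18
Reactants: 25 (5R)-5-[(1S)-1-chloro-2-methylidenebut-3-enyl]-3-iodo-4-(naphthalen-2-ylmethoxy)furan-2(5H)-one
Product: 27 (5R)-5-[(1S)-1-chloro-2-methylidenebut-3-enyl]-3-(hydroxymethyl)-4-(naphthalen-2-ylmethoxy)furan-2(5H)-one, via alkenylmagnesium chloride 26 (not isolated)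
Conditions: i-PrMgCl·LiCl, THF, −78 °C; then CH2O (gas), −78 → 0 °C
Reagents that add atoms: formaldehyde, C=O
Why: Iodine–magnesium exchange (Knochel turbo-Grignard) on the activated alkenyl iodide followed by hydroxymethylation with formaldehyde.

Step 19
Reactants: 27 (5R)-5-[(1S)-1-chloro-2-methylidenebut-3-enyl]-3-(hydroxymethyl)-4-(naphthalen-2-ylmethoxy)furan-2(5H)-one
Product: 28 (5R)-3-(bromomethyl)-5-[(1S)-1-chloro-2-methylidenebut-3-enyl]-4-(naphthalen-2-ylmethoxy)furan-2(5H)-one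
Conditions: CBr4, PPh3, CH2Cl2, 0 °C
Reagents that add atoms: tetrabromomethane, BrC(Br)(Br)Br
Why: Appel bromination of the primary allylic alcohol under neutral conditions.

Step 20
Reactants: 14 (1S,2S,5S,6R)-2,6-dimethyl-5-(naphthalen-2-ylmethoxy)-2-[(1S)-1-(triethylsilyloxy)prop-2-enyl]cyclohex-3-ene-1-carbaldehyde; 28 (5R)-3-(bromomethyl)-5-[(1S)-1-chloro-2-methylidenebut-3-enyl]-4-(naphthalen-2-ylmethoxy)furan-2(5H)-one
Product: 31 (R)-[cyclohexenyl][(2R,3R)-2-[(1S)-1-chloro-2-methylidenebut-3-enyl]-4-methylidene-3-(naphthalen-2-ylmethoxy)-5-oxooxolan-3-yl]methyl acetate (C8–C9 coupled seco-tetraene), via allylzinc bromide 29 (not isolated), via bromozinc alkoxide 30 (not isolated)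
Conditions: Zn dust, THF, 0 °C → rt; then Ac2O, DMAP (cat.), 0 °C
Reagents that add atoms: acetic anhydride, CC(=O)OC(C)=O
Why: Zinc Barbier (Dreiding–Schmidt-type) γ-allylation through a closed chair, with C9 bonding to the alkoxy-bearing γ-carbon on the lactone face anti to the C7 side chain and the aldehyde substituent equatorial, sets C8 (8R) and C9 (9R), and the alkoxide is acetylated in situ before it can translactonise.

Step 21
Reactants: 31 C8–C9 coupled seco-tetraene acetate (α-methylene lactone)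
Product: 33 17R-methyl lactone (17,18-dihydro-31; Me-18 cis to the C8 oxygen), via 17-epimer 32 (not isolated)
Conditions: NaBH4, MeOH–THF, −20 °C; then DBU (cat.), toluene, rt
Reagents that add atoms: none
Why: Conjugate hydride reduction of the α-methylene-γ-lactone followed by base equilibration at the epimerisable C17 to the isomer with the methyl anti to the bulky C9 branch.

Step 22
Reactants: 33 17R-methyl lactone, 2-O-TES
Product: 34 RCM precursor with free (S)-configured C2 allylic alcohol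
Conditions: HF·pyridine, pyridine, THF, 0 °C
Reagents that add atoms: none
Why: Selective cleavage of the secondary TES ether; the NAP ethers, acetate, lactone and allylic chloride are stable to buffered fluoride.

Step 23
Reactants: 34 RCM precursor with free C2 allylic alcohol
Product: 35 (2S,3Z)-9-acetoxy-6-chloro-2-hydroxy-8,12-bis(naphthalen-2-ylmethoxy)briara-3,5(16),13-trien-19-oic acid 19,7-lactone
Conditions: Grubbs II (15 mol %), toluene (0.5 mM), 80 °C
Reagents that add atoms: none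
Why: Ring-closing metathesis between the allylic-alcohol vinyl group and the monosubstituted terminus of the 1,3-diene closes the ten-membered ring, with ring strain enforcing the Z C3=C4 alkene and the 1,1-disubstituted C5=C16 and cyclohexene alkenes inert.

Step 24
Reactants: 35 macrocyclic triene
Product: 37 (2R,3S,4R,13S,14R)-3,4:13,14-bis-epoxide of 35, via monoepoxide 36 (not isolated)
Conditions: VO(acac)2 (10 mol %), t-BuOOH (3 equiv), CH2Cl2, 0 °C → rt
Reagents that add atoms: tert-butyl hydroperoxide, CC(C)(C)OO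
Why: Vanadium-catalysed hydroxyl-directed epoxidation: the C2 vanadate delivers oxygen to the allylic Z-alkene on the hydroxyl face (threo, A(1,3) control) and then to the homoallylic C13=C14 alkene on the α face that carries the C2 side chain.

Step 25
Reactants: 37 bis-epoxide with 2R alcohol
Product: 38 2-oxo derivative of 37 (α,β-epoxy ketone)
Conditions: Dess–Martin periodinane, NaHCO3, CH2Cl2, 0 °C
Reagents that add atoms: none
Why: Buffered Dess–Martin oxidation of the hindered secondary alcohol without epoxide opening.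

Step 26
Reactants: 38 2-oxo bis-epoxide
Product: 39 8,12-di-O-(2-naphthylmethyl) ether of the target (2S alcohol)
Conditions: Zn(BH4)2, Et2O, −30 °C
Reagents that add atoms: none
Why: Chelation-controlled reduction of the α,β-epoxy ketone (zinc bridges carbonyl and oxirane oxygens) gives the erythro epoxy alcohol, a net inversion at C2 to the 2S configuration.

Step 27
Reactants: 39 8,12-di-O-(2-naphthylmethyl) ether of the target
Product: 40 CNP0314105.1 (target)
Conditions: DDQ, CH2Cl2–pH 7 buffer, rt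
Reagents that add atoms: none
Why: Oxidative cleavage of both naphthylmethyl ethers under neutral conditions leaves the epoxides, allylic chloride, acetate and lactone intact.

## Compound list

1 | (E)-4-(dimethylamino)but-3-en-2-one | CC(=O)/C=C/N(C)C | starting material
2 | (E)-3-(tert-butyldimethylsilyloxy)-N,N-dimethylbuta-1,3-dien-1-amine | CN(C)/C=C/C(=C)O[Si](C)(C)C(C)(C)C | intermediate
3 | (E)-4,4-dimethoxy-2-methylbut-2-enal | O=C/C(C)=C/C(OC)OC | starting material
4 | endo cycloadduct: (1R,6S)-4-(tert-butyldimethylsilyloxy)-2-(dimethylamino)-6-(dimethoxymethyl)-1-methylcyclohex-3-ene-1-carbaldehyde, NMe2 cis to CHO | O=C[C@]1(C)[C@H](CC(O[Si](C)(C)C(C)(C)C)=C[C@@H]1N(C)C)C(OC)OC | intermediate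
5 | (1S,6S)-6-(dimethoxymethyl)-1-methyl-4-oxocyclohex-2-ene-1-carbaldehyde | O=C[C@]1(C)[C@H](CC(=O)C=C1)C(OC)OC | intermediate
6 | (4S,5S)-5-(dimethoxymethyl)-4-[(1S)-1-hydroxyprop-2-enyl]-4-methylcyclohex-2-en-1-one | C=C[C@H](O)[C@]1(C)[C@H](CC(=O)C=C1)C(OC)OC | intermediate
7 | (4S,5S)-5-(dimethoxymethyl)-4-methyl-4-[(1S)-1-(triethylsilyloxy)prop-2-enyl]cyclohex-2-en-1-one | C=C[C@H](O[Si](CC)(CC)CC)[C@]1(C)[C@H](CC(=O)C=C1)C(OC)OC | intermediate
8 | lithium cross-conjugated dienolate of 7 | C=C[C@H](O[Si](CC)(CC)CC)[C@]1(C)[C@H](C=C(O[Li])C=C1)C(OC)OC | intermediate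
9 | (4S,5S,6S)-5-(dimethoxymethyl)-4,6-dimethyl-4-[(1S)-1-(triethylsilyloxy)prop-2-enyl]cyclohex-2-en-1-one (6-Me trans to acetal) | C=C[C@H](O[Si](CC)(CC)CC)[C@]1(C)[C@H]([C@H](C)C(=O)C=C1)C(OC)OC | intermediate
10 | lithium cross-conjugated dienolate of 9 | C=C[C@H](O[Si](CC)(CC)CC)[C@]1(C)[C@H](C(C)=C(O[Li])C=C1)C(OC)OC | intermediate
11 | (4S,5S,6R)-5-(dimethoxymethyl)-4,6-dimethyl-4-[(1S)-1-(triethylsilyloxy)prop-2-enyl]cyclohex-2-en-1-one (6-Me cis to acetal) | C=C[C@H](O[Si](CC)(CC)CC)[C@]1(C)[C@H]([C@@H](C)C(=O)C=C1)C(OC)OC | intermediate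
12 | (1S,4S,5S,6R)-5-(dimethoxymethyl)-4,6-dimethyl-4-[(1S)-1-(triethylsilyloxy)prop-2-enyl]cyclohex-2-en-1-ol | C=C[C@H](O[Si](CC)(CC)CC)[C@]1(C)[C@H]([C@@H](C)[C@@H](O)C=C1)C(OC)OC | intermediate
13 | 2-naphthylmethyl ether of 12 at the ring hydroxyl | C=C[C@H](O[Si](CC)(CC)CC)[C@]1(C)[C@H]([C@@H](C)[C@@H](OCc2ccc3ccccc3c2)C=C1)C(OC)OC | intermediate
14 | (1S,2S,5S,6R)-2,6-dimethyl-5-(naphthalen-2-ylmethoxy)-2-[(1S)-1-(triethylsilyloxy)prop-2-enyl]cyclohex-3-ene-1-carbaldehyde | C=C[C@H](O[Si](CC)(CC)CC)[C@]1(C)[C@H]([C@@H](C)[C@@H](OCc2ccc3ccccc3c2)C=C1)C=O | intermediate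
15 | (E)-pent-2-en-4-yn-1-ol | OC/C=C/C#C | starting material
16 | [(2R,3R)-3-ethynyloxiran-2-yl]methanol | OC[C@H]1O[C@@H]1C#C | intermediate
17 | (2R,3S)-3-chloropent-4-yne-1,2-diol | OC[C@@H](O)[C@@H](Cl)C#C | intermediate
18 | (2R,3S)-3-chloro-2-hydroxypent-4-ynoic acid | OC(=O)[C@@H](O)[C@@H](Cl)C#C | intermediate
19 | naphthalen-2-ylmethyl (2R,3S)-3-chloro-2-hydroxypent-4-ynoate | O=C(OCc1ccc2ccccc2c1)[C@@H](O)[C@@H](Cl)C#C | intermediate
20 | methyl (triphenylphosphoranylidene)acetate | COC(=O)C=P(c1ccccc1)(c1ccccc1)c1ccccc1 | starting material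
21 | (triphenylphosphoranylidene)ethenone | O=C=C=P(c1ccccc1)(c1ccccc1)c1ccccc1 | intermediate
22 | ester ylide: 19 O-acylated at the 2-hydroxyl by (triphenylphosphoranylidene)acetyl | O=C(OCc1ccc2ccccc2c1)[C@@H](OC(=O)C=P(c1ccccc1)(c1ccccc1)c1ccccc1)[C@@H](Cl)C#C | intermediate
23 | (5R)-5-[(1S)-1-chloroprop-2-ynyl]-4-(naphthalen-2-ylmethoxy)furan-2(5H)-one | O=C1C=C(OCc2ccc3ccccc3c2)[C@H]([C@@H](Cl)C#C)O1 | intermediate
24 | (5R)-5-[(1S)-1-chloroprop-2-ynyl]-3-iodo-4-(naphthalen-2-ylmethoxy)furan-2(5H)-one | O=C1C(I)=C(OCc2ccc3ccccc3c2)[C@H]([C@@H](Cl)C#C)O1 | intermediate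
25 | (5R)-5-[(1S)-1-chloro-2-methylidenebut-3-enyl]-3-iodo-4-(naphthalen-2-ylmethoxy)furan-2(5H)-one | O=C1C(I)=C(OCc2ccc3ccccc3c2)[C@H]([C@@H](Cl)C(=C)C=C)O1 | intermediate
26 | 3-(chloromagnesio) analogue of 25 (alkenylmagnesium chloride) | O=C1C([Mg]Cl)=C(OCc2ccc3ccccc3c2)[C@H]([C@@H](Cl)C(=C)C=C)O1 | intermediate
27 | (5R)-5-[(1S)-1-chloro-2-methylidenebut-3-enyl]-3-(hydroxymethyl)-4-(naphthalen-2-ylmethoxy)furan-2(5H)-one | O=C1C(CO)=C(OCc2ccc3ccccc3c2)[C@H]([C@@H](Cl)C(=C)C=C)O1 | intermediate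
28 | (5R)-3-(bromomethyl)-5-[(1S)-1-chloro-2-methylidenebut-3-enyl]-4-(naphthalen-2-ylmethoxy)furan-2(5H)-one | O=C1C(CBr)=C(OCc2ccc3ccccc3c2)[C@H]([C@@H](Cl)C(=C)C=C)O1 | intermediate
29 | allylzinc bromide from 28 (BrZn–CH2 on the lactone C3) | O=C1C(C[Zn]Br)=C(OCc2ccc3ccccc3c2)[C@H]([C@@H](Cl)C(=C)C=C)O1 | intermediate
30 | bromozinc C9-alkoxide of the (8R,9R) Barbier adduct of 14 and 29 | C=C[C@H](O[Si](CC)(CC)CC)[C@]1(C)[C@H]([C@@H](C)[C@@H](OCc2ccc3ccccc3c2)C=C1)[C@@H](O[Zn]Br)[C@]1(OCc2ccc3ccccc3c2)C(=C)C(=O)O[C@H]1[C@@H](Cl)C(=C)C=C | intermediate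
31 | (R)-[(1S,2S,5S,6R)-2,6-dimethyl-5-(naphthalen-2-ylmethoxy)-2-[(1S)-1-(triethylsilyloxy)prop-2-enyl]cyclohex-3-enyl][(2R,3R)-2-[(1S)-1-chloro-2-methylidenebut-3-enyl]-4-methylidene-3-(naphthalen-2-ylmethoxy)-5-oxooxolan-3-yl]methyl acetate | C=C[C@H](O[Si](CC)(CC)CC)[C@]1(C)[C@H]([C@@H](C)[C@@H](OCc2ccc3ccccc3c2)C=C1)[C@@H](OC(C)=O)[C@]1(OCc2ccc3ccccc3c2)C(=C)C(=O)O[C@H]1[C@@H](Cl)C(=C)C=C | intermediate
32 | 17S (4S-methyl oxolanone) epimer of 33 | C=C[C@H](O[Si](CC)(CC)CC)[C@]1(C)[C@H]([C@@H](C)[C@@H](OCc2ccc3ccccc3c2)C=C1)[C@@H](OC(C)=O)[C@]1(OCc2ccc3ccccc3c2)[C@H](C)C(=O)O[C@H]1[C@@H](Cl)C(=C)C=C | intermediate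
33 | 17,18-dihydro-31 with (2R,3R,4R)-4-methyl-5-oxooxolane (17R) | C=C[C@H](O[Si](CC)(CC)CC)[C@]1(C)[C@H]([C@@H](C)[C@@H](OCc2ccc3ccccc3c2)C=C1)[C@@H](OC(C)=O)[C@]1(OCc2ccc3ccccc3c2)[C@@H](C)C(=O)O[C@H]1[C@@H](Cl)C(=C)C=C | intermediate
34 | desilylated 33: free (1S)-1-hydroxyprop-2-enyl group (RCM precursor) | C=C[C@H](O)[C@]1(C)[C@H]([C@@H](C)[C@@H](OCc2ccc3ccccc3c2)C=C1)[C@@H](OC(C)=O)[C@]1(OCc2ccc3ccccc3c2)[C@@H](C)C(=O)O[C@H]1[C@@H](Cl)C(=C)C=C | intermediate
35 | (2S,3Z,6S,7R,8R,9R,17R)-9-acetoxy-6-chloro-2-hydroxy-8,12-bis(naphthalen-2-ylmethoxy)briara-3,5(16),13-trien-19-oic acid 19,7-lactone (other centres as in 40) | C=C1/C=C\[C@H](O)[C@]2(C)[C@H]([C@@H](C)[C@@H](OCc3ccc4ccccc4c3)C=C2)[C@@H](OC(C)=O)[C@]2(OCc3ccc4ccccc4c3)[C@@H](C)C(=O)O[C@H]2[C@H]1Cl | intermediate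
36 | (2R,3S,4R)-3,4-epoxide of 35 (C13=C14 intact) | C=C1[C@H]2O[C@H]2[C@H](O)[C@]2(C)[C@H]([C@@H](C)[C@@H](OCc3ccc4ccccc4c3)C=C2)[C@@H](OC(C)=O)[C@]2(OCc3ccc4ccccc4c3)[C@@H](C)C(=O)O[C@H]2[C@H]1Cl | intermediate
37 | (2R,3S,4R,13S,14R)-3,4:13,14-bis-epoxide (2-epi-39) | C=C1[C@H]2O[C@H]2[C@H](O)[C@]2(C)[C@H]([C@@H](C)[C@@H](OCc4ccc5ccccc5c4)[C@@H]3O[C@@H]32)[C@@H](OC(C)=O)[C@]2(OCc3ccc4ccccc4c3)[C@@H](C)C(=O)O[C@H]2[C@H]1Cl | intermediate
38 | 2-oxo derivative of 37 | C=C1[C@H]2O[C@H]2C(=O)[C@]2(C)[C@H]([C@@H](C)[C@@H](OCc4ccc5ccccc5c4)[C@@H]3O[C@@H]32)[C@@H](OC(C)=O)[C@]2(OCc3ccc4ccccc4c3)[C@@H](C)C(=O)O[C@H]2[C@H]1Cl | intermediate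
39 | 8,12-di-O-(naphthalen-2-ylmethyl) ether of 40 (2S) | C=C1[C@H]2O[C@H]2[C@@H](O)[C@]2(C)[C@H]([C@@H](C)[C@@H](OCc4ccc5ccccc5c4)[C@@H]3O[C@@H]32)[C@@H](OC(C)=O)[C@]2(OCc3ccc4ccccc4c3)[C@@H](C)C(=O)O[C@H]2[C@H]1Cl | intermediate
40 | (1S,2S,3S,4R,6S,7R,8R,9R,10S,11R,12R,13S,14R,17R)-9-acetoxy-6-chloro-3,4:13,14-diepoxy-2,8,12-trihydroxybriar-5(16)-en-19-oic acid 19,7-lactone (CNP0314105.1) | C=C1[C@H]2O[C@H]2[C@@H](O)[C@]2(C)[C@H]([C@@H](C)[C@@H](O)[C@@H]3O[C@@H]32)[C@@H](OC(C)=O)[C@]2(O)[C@@H](C)C(=O)O[C@H]2[C@H]1Cl | target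

## Step count and risks

Total steps: 27.
Longest linear sequence: 17 steps (1–9 then 20–27; the lactone branch 10–13, 15–19 then 20–27 is equally long), i.e. 17/27.

Steps most likely to fail:

Step 20 (C8–C9 union). The γ-attack has to build a quaternary alkoxy carbon against a hindered aldehyde, and attack at the unhindered CH2 terminus or translactonisation could win. The fallback sets out from iodide 25 and delivers the allyl unit as an isolable boronate instead of an organozinc. Iodine–magnesium exchange of 25 (i-PrMgCl·LiCl, −78 °C) and trapping with ClCH2Bpin (Matteson 1,2-metallate shift) gives the 2-alkoxycarbonyl allylboronate (5R)-5-[(1S)-1-chloro-2-methylidenebut-3-enyl]-4-(naphthalen-2-ylmethoxy)-3-[(pinacolboryl)methyl]furan-2(5H)-one F1. Sc(OTf)3-catalysed allylboration of aldehyde 14 through the same closed chair then gives, after work-up, the free (8R,9R) homoallylic alcohol F2. Acetylation (Ac2O, DMAP) brings the material back to the route at 31.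

Step 23 (ten-membered RCM). Oligomerisation, or isomerisation of the allylic alcohol to an ethyl ketone, may outrun closure of the strained Z-diene ring. The fallback sets out from 34 and changes the alkene partner to a vinyl ketone. Oxidation of 34 (MnO2) gives the enone F3, a type-II olefin that cannot isomerise and homodimerises slowly. RCM (Hoveyda–Grubbs II, toluene, 80–110 °C) gives the cross-conjugated macrocyclic dienone F4. Reduction with (R)-Me-CBS/catecholborane (tert-alkyl as the large group; the C2 epimer is recycled by re-oxidation) returns to the route at 35.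

Step 24 (one-pot double directed epoxidation). The homoallylic C13=C14 epoxidation may be slow or unselective, or the C5=C16 alkene may be attacked by the excess oxidant. The fallback sets out from 35 and separates the two events. With 1.1 equiv t-BuOOH at −20 °C only the allylic alkene reacts and monoepoxide 36 is isolated. Dess–Martin oxidation gives the mono-epoxy ketone F5, and Zn(BH4)2 reduction gives the (2S)-alcohol F6. Epoxidation of F6 with mCPBA (NaHCO3, CH2Cl2, 0 °C) then places oxygen on the α face of C13=C14, anti to the 12-O-naphthylmethyl group and hydrogen-bond-guided by the α-side-chain hydroxyl, and rejoins the route at 39.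

## Further compounds

F1 | step 20 | (5R)-5-[(1S)-1-chloro-2-methylidenebut-3-enyl]-4-(naphthalen-2-ylmethoxy)-3-[(4,4,5,5-tetramethyl-1,3,2-dioxaborolan-2-yl)methyl]furan-2(5H)-one | O=C1C(CB2OC(C)(C)C(C)(C)O2)=C(OCc2ccc3ccccc3c2)[C@H]([C@@H](Cl)C(=C)C=C)O1
F2 | step 20 | free (8R,9R) homoallylic alcohol corresponding to acetate 31 | C=C[C@H](O[Si](CC)(CC)CC)[C@]1(C)[C@H]([C@@H](C)[C@@H](OCc2ccc3ccccc3c2)C=C1)[C@@H](O)[C@]1(OCc2ccc3ccccc3c2)C(=C)C(=O)O[C@H]1[C@@H](Cl)C(=C)C=C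
F3 | step 23 | vinyl ketone (2-oxo analogue) of 34 | C=CC(=O)[C@]1(C)[C@H]([C@@H](C)[C@@H](OCc2ccc3ccccc3c2)C=C1)[C@@H](OC(C)=O)[C@]1(OCc2ccc3ccccc3c2)[C@@H](C)C(=O)O[C@H]1[C@@H](Cl)C(=C)C=C
F4 | step 23 | (3Z)-2-oxo analogue of 35 (macrocyclic cross-conjugated dienone) | C=C1/C=C\C(=O)[C@]2(C)[C@H]([C@@H](C)[C@@H](OCc3ccc4ccccc4c3)C=C2)[C@@H](OC(C)=O)[C@]2(OCc3ccc4ccccc4c3)[C@@H](C)C(=O)O[C@H]2[C@H]1Cl
F5 | step 24 | 2-oxo derivative of monoepoxide 36 (C13=C14 intact) | C=C1[C@H]2O[C@H]2C(=O)[C@]2(C)[C@H]([C@@H](C)[C@@H](OCc3ccc4ccccc4c3)C=C2)[C@@H](OC(C)=O)[C@]2(OCc3ccc4ccccc4c3)[C@@H](C)C(=O)O[C@H]2[C@H]1Cl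
F6 | step 24 | (2S)-epimer of monoepoxide 36 (C13=C14 intact) | C=C1[C@H]2O[C@H]2[C@@H](O)[C@]2(C)[C@H]([C@@H](C)[C@@H](OCc3ccc4ccccc4c3)C=C2)[C@@H](OC(C)=O)[C@]2(OCc3ccc4ccccc4c3)[C@@H](C)C(=O)O[C@H]2[C@H]1Cl
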